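**Retrosynthetic overview**
1. Oxirane last: reagent-controlled (Shi) epoxidation of the Z C1=C10 olefin of the 3-hydroxy (Z,Z)-germacradienolide.
2. Ten-membered carbocycle second: ring-closing metathesis (C1=C10) between an allyl group on C3 and a methallyl group on C8.
3. Key disconnection C7–C8 (new method): a butenolide-embedded allylboronate adds to 3-methylbut-3-enal and gives the α-methylene-γ-lactone, C7 and C8 in one step.
4. Lactone ring first: butenolide boronate from a γ-hydroxy ynoate (hydroalumination, borylmethylation, lactonisation); C6 from catalytic asymmetric alkynylation of a Z-enal.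
5. Z-Enal from 3-(trimethylsilyl)propynal: Brown allylation (C3), ynoate formation, syn methylcupration (Z C4=C5).

Assumption: the SMILES is taken as drawn, i.e. germacrane numbering, (1R,3S,6S,7S,8R,10S), 4Z, cis-fused 1,10-epoxide (C2 and C9 cis), 6,12-olide, 8-O-isobutyrate.
Abbreviations: TBS = tert-butyldimethylsilyl; Bpin = 4,4,5,5-tetramethyl-1,3,2-dioxaborolan-2-yl.

**Step 1**
Reactants: 1 3-(trimethylsilyl)prop-2-ynal
Product: 3 (3S)-1-(trimethylsilyl)hex-5-en-1-yn-3-ol, via diisopinocampheylborinate ester 2 (not isolated)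
Conditions: (−)-Ipc2B(allyl), Et2O, −78 °C; then NaBO3·4H2O, THF/H2O, rt
Reagents that add atoms: (−)-B-allyldiisopinocampheylborane [(−)-Ipc2B(allyl), from (+)-α-pinene], C=CCB([C@@H]1C[C@@H]2C[C@H]([C@H]1C)C2(C)C)[C@@H]1C[C@@H]2C[C@H]([C@H]1C)C2(C)C
Why: Brown asymmetric allylboration through a closed chair transition state, in which the (+)-α-pinene-derived reagent adds allyl to the Si face of the ynal and so sets C3 as (S).

**Step 2**
Reactants: 3 (3S)-1-(trimethylsilyl)hex-5-en-1-yn-3-ol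
Product: 5 (3S)-3-(TBS-oxy)hex-5-en-1-yne, via bis-silylated enyne 4 (not isolated)
Conditions: TBSCl, imidazole, DMF, rt; then K2CO3, MeOH, rt
Reagents that add atoms: tert-butyldimethylsilyl chloride (TBSCl), CC(C)(C)[Si](C)(C)Cl
Why: Silyl ether formation followed by selective methanolysis of the C(sp)–SiMe3 bond, to which the O–TBS ether is stable; C3 is not touched.

**Step 3**
Reactants: 5 (3S)-3-(TBS-oxy)hex-5-en-1-yne
Product: 7 methyl (4S)-4-(TBS-oxy)hept-6-en-2-ynoate, via lithium acetylide 6 (not isolated)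
Conditions: n-BuLi, THF, −78 °C; then ClCO2Me, −78 → 0 °C
Reagents that add atoms: methyl chloroformate, COC(Cl)=O
Why: Deprotonation of the terminal alkyne and C-acylation of the acetylide with a chloroformate gives the ynoate (C6 of the target) without affecting C3.

**Step 4**
Reactants: 7 methyl (4S)-4-(TBS-oxy)hept-6-en-2-ynoate
Product: 8 methyl (2Z,4S)-4-(TBS-oxy)-3-methylhepta-2,6-dienoate
Conditions: Me2CuLi (from CuI, MeLi), THF, −78 °C; aq. NH4Cl at −78 °C
Reagents that add atoms: lithium dimethylcuprate (Me2CuLi), [Li+].C[Cu-]C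
Why: Organocuprate conjugate addition to the ynoate is a syn carbometalation, and protonation at low temperature with retention places Me and H cis, so C3 and C6 are cis and the Z C4=C5 olefin is fixed.

**Step 5**
Reactants: 8 methyl (2Z,4S)-4-(TBS-oxy)-3-methylhepta-2,6-dienoate
Product: 9 (2Z,4S)-4-(TBS-oxy)-3-methylhepta-2,6-dien-1-ol
Conditions: iBu2AlH, CH2Cl2, −78 °C; aq. KNaC4H4O6 work-up
Reagents that add atoms: none
Why: 1,2-Reduction of the enoate ester by the aluminium hydride gives the allylic alcohol with olefin geometry and C3 unchanged.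

**Step 6**
Reactants: 9 (2Z,4S)-4-(TBS-oxy)-3-methylhepta-2,6-dien-1-ol
Product: 10 (2Z,4S)-4-(TBS-oxy)-3-methylhepta-2,6-dienal
Conditions: Dess–Martin periodinane, NaHCO3, CH2Cl2, 0 °C; used at once
Reagents that add atoms: none
Why: Buffered Dess–Martin oxidation of the allylic alcohol avoids acid and so preserves the Z geometry of the γ-silyloxy enal.

**Step 7**
Reactants: 10 (2Z,4S)-4-(TBS-oxy)-3-methylhepta-2,6-dienal; 11 methyl propiolate
Product: 12 methyl (4S,5Z,7S)-4-hydroxy-6-methyl-7-(TBS-oxy)deca-5,9-dien-2-ynoate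
Conditions: (R,R)-ProPhenol (20 mol%), Me2Zn, toluene, 0 °C; aq. NH4Cl
Reagents that add atoms: none
Why: Trost zinc–ProPhenol asymmetric alkynylation, in which the dinuclear zinc alkynylide is delivered under catalyst control to the Re face of the enal (ligand antipode chosen accordingly), forms C6–C7 and sets C6 as (S).

**Step 8**
Reactants: 12 methyl (4S,5Z,7S)-4-hydroxy-6-methyl-7-(TBS-oxy)deca-5,9-dien-2-ynoate
Product: 15 (5S)-5-[(1Z,3S)-3-(TBS-oxy)-2-methylhexa-1,5-dien-1-yl]-3-(Bpin-methyl)furan-2(5H)-one, via α-alumino enoate 13 (not isolated), via open-chain allylboronate 14 (not isolated)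
Conditions: iBu2AlH (2.2 equiv), HMPA, THF, 0 °C; then ICH2Bpin, 0 °C → rt; aq. citric acid
Reagents that add atoms: 2-(iodomethyl)-4,4,5,5-tetramethyl-1,3,2-dioxaborolane (ICH2Bpin), CC1(C)OB(CI)OC1(C)C
Why: Hydroalumination of the ynoate (syn, Al on the α-carbon) followed by Matteson-type 1,2-migration of the alkenyl group on the (iodomethyl)boronate ate complex forms C11–C13 with retention, and because H7 is cis to CH2B the C6 oxygen is cis to the ester and closes the butenolide without touching C6.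

**Step 9**
Reactants: 16 3-methylbut-3-en-1-ol
Product: 17 3-methylbut-3-enal
Conditions: Dess–Martin periodinane, NaHCO3, CH2Cl2, 0 °C; cold solution used directly
Reagents that add atoms: none
Why: Buffered Dess–Martin oxidation gives the β,γ-unsaturated aldehyde, which is kept cold and used immediately so that it does not conjugate to 3-methylbut-2-enal.

**Step 10**
Reactants: 15 (5S)-5-[(1Z,3S)-3-(TBS-oxy)-2-methylhexa-1,5-dien-1-yl]-3-(Bpin-methyl)furan-2(5H)-one; 17 3-methylbut-3-enal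
Product: 19 (4S,5S)-5-[(1Z,3S)-3-(TBS-oxy)-2-methylhexa-1,5-dien-1-yl]-4-[(1R)-1-hydroxy-3-methylbut-3-en-1-yl]-3-methylideneoxolan-2-one, via pinacol borate 18 (not isolated)
Conditions: Sc(OTf)3 (10 mol%), toluene, −78 → −30 °C; aq. NaHCO3
Reagents that add atoms: none
Why: Proposed new method: allylboration of an aldehyde by a butenolide-embedded (endocyclic) 2-(borylmethyl)enoate under Sc(OTf)3 catalysis, in which boron binds the aldehyde in a closed six-membered chair transition state, the ring-locked geometry (C6 trans to CH2B, an E-crotyl equivalent) gives the anti C7/C8 relationship (8R), the aldehyde approaches the face of C7 opposite to the C6 side chain (trans lactone, 7S), the allylic transposition delivers the α-methylene lactone directly and the lactone oxygen stays on C6 because the ring pre-exists; the closest known reaction types are the Lewis acid-catalysed additions of acyclic 2-alkoxycarbonyl allylboronates to aldehydes and the chromium-mediated anti-selective allylation with 3-(bromomethyl)furan-2(5H)-one.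

**Step 11**
Reactants: 19 (4S,5S)-5-[(1Z,3S)-3-(TBS-oxy)-2-methylhexa-1,5-dien-1-yl]-4-[(1R)-1-hydroxy-3-methylbut-3-en-1-yl]-3-methylideneoxolan-2-one
Product: 20 (1R)-1-[(2S,3S)-2-[(1Z,3S)-3-(TBS-oxy)-2-methylhexa-1,5-dien-1-yl]-4-methylidene-5-oxooxolan-3-yl]-3-methylbut-3-en-1-yl 2-methylpropanoate
Conditions: iPrCOCl, pyridine, DMAP (cat.), CH2Cl2, 0 °C
Reagents that add atoms: isobutyryl chloride, CC(C)C(Cl)=O
Why: DMAP-catalysed esterification of the only free hydroxyl (C8) installs the isobutyrate with no stereocentre affected.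

**Step 12**
Reactants: 20 (1R)-1-[(2S,3S)-2-[(1Z,3S)-3-(TBS-oxy)-2-methylhexa-1,5-dien-1-yl]-4-methylidene-5-oxooxolan-3-yl]-3-methylbut-3-en-1-yl 2-methylpropanoate
Product: 21 (3aS,4R,6Z,9S,10Z,11aS)-6,10-dimethyl-3-methylidene-2-oxo-9-(TBS-oxy)-2,3,3a,4,5,8,9,11a-octahydrocyclodeca[b]furan-4-yl 2-methylpropanoate
Conditions: second-generation Hoveyda–Grubbs catalyst RuCl2(H2IMes)(=CH-C6H4-2-OiPr) (10 mol%), 1,4-benzoquinone (10 mol%), toluene (1 mM), 80 °C, Ar sparge
Reagents that add atoms: none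
Why: Ring-closing metathesis initiates at the allyl group and closes onto the 1,1-disubstituted olefin, and the ten-membered ring held by the trans lactone and the Z C4=C5 olefin can only accommodate a Z C1=C10 double bond.

**Step 13**
Reactants: 21 (3aS,4R,6Z,9S,10Z,11aS)-6,10-dimethyl-3-methylidene-2-oxo-9-(TBS-oxy)-2,3,3a,4,5,8,9,11a-octahydrocyclodeca[b]furan-4-yl 2-methylpropanoate
Product: 22 (3aS,4R,6Z,9S,10Z,11aS)-9-hydroxy-6,10-dimethyl-3-methylidene-2-oxo-2,3,3a,4,5,8,9,11a-octahydrocyclodeca[b]furan-4-yl 2-methylpropanoate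
Conditions: HF·pyridine, pyridine, THF, 0 °C → rt
Reagents that add atoms: none
Why: Buffered fluoride-mediated silyl ether cleavage frees the C3 hydroxyl while ester, lactone and olefins stay inert.

**Step 14**
Reactants: 22 (3aS,4R,6Z,9S,10Z,11aS)-9-hydroxy-6,10-dimethyl-3-methylidene-2-oxo-2,3,3a,4,5,8,9,11a-octahydrocyclodeca[b]furan-4-yl 2-methylpropanoate
Product: 23 (1R,3S,4Z,6S,7S,8R,10S)-1,10-epoxy-3-hydroxy-8-(2-methylpropanoyloxy)germacra-4,11(13)-dien-12,6-olide (CNP0261225.1)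
Conditions: D-fructose-derived Shi ketone (30 mol%), Oxone (2KHSO5·KHSO4·K2SO4), K2CO3, Bu4NHSO4, Na2B4O7/Na2EDTA buffer (pH 10.5), MeCN–CH2(OMe)2–H2O, 0 °C
Reagents that add atoms: potassium peroxymonosulfate (active component of Oxone), [K+].[O-]S(=O)(=O)OO
Why: Shi asymmetric epoxidation, in which the chiral dioxirane attacks the most electron-rich olefin (C1=C10; C4=C5 is deactivated by two allylic C–O bonds and C11=C13 is electron-poor) through the spiro transition state, whose facial sense for a trisubstituted cyclic olefin with this ketone [as in (R,R)-1-phenylcyclohexene oxide] corresponds to (1R,10S).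

**Compound list**
1 | 3-(trimethylsilyl)prop-2-ynal | C[Si](C)(C)C#CC=O | starting material
2 | (3S)-1-(trimethylsilyl)hex-5-en-1-yn-3-yl diisopinocampheylborinate | C[Si](C)(C)C#C[C@@H](OB([C@@H]1C[C@@H]2C[C@H]([C@H]1C)C2(C)C)[C@@H]1C[C@@H]2C[C@H]([C@H]1C)C2(C)C)CC=C | intermediate
3 | (3S)-1-(trimethylsilyl)hex-5-en-1-yn-3-ol | C[Si](C)(C)C#C[C@@H](O)CC=C | intermediate
4 | (3S)-3-(TBS-oxy)-1-(trimethylsilyl)hex-5-en-1-yne | C[Si](C)(C)C#C[C@@H](O[Si](C)(C)C(C)(C)C)CC=C | intermediate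
5 | (3S)-3-(TBS-oxy)hex-5-en-1-yne | C#C[C@@H](O[Si](C)(C)C(C)(C)C)CC=C | intermediate
6 | lithium acetylide of 5 | [Li]C#C[C@@H](O[Si](C)(C)C(C)(C)C)CC=C | intermediate
7 | methyl (4S)-4-(TBS-oxy)hept-6-en-2-ynoate | COC(=O)C#C[C@@H](O[Si](C)(C)C(C)(C)C)CC=C | intermediate
8 | methyl (2Z,4S)-4-(TBS-oxy)-3-methylhepta-2,6-dienoate | COC(=O)/C=C(/C)[C@@H](O[Si](C)(C)C(C)(C)C)CC=C | intermediate
9 | (2Z,4S)-4-(TBS-oxy)-3-methylhepta-2,6-dien-1-ol | OC/C=C(/C)[C@@H](O[Si](C)(C)C(C)(C)C)CC=C | intermediate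
10 | (2Z,4S)-4-(TBS-oxy)-3-methylhepta-2,6-dienal | O=C/C=C(/C)[C@@H](O[Si](C)(C)C(C)(C)C)CC=C | intermediate
11 | methyl propiolate | C#CC(=O)OC | starting material
12 | methyl (4S,5Z,7S)-4-hydroxy-6-methyl-7-(TBS-oxy)deca-5,9-dien-2-ynoate | COC(=O)C#C[C@@H](O)/C=C(/C)[C@@H](O[Si](C)(C)C(C)(C)C)CC=C | intermediate
13 | methyl (2E,4S,5Z,7S)-2-(diisobutylalumanyl)-4-[(diisobutylalumanyl)oxy]-6-methyl-7-(TBS-oxy)deca-2,5,9-trienoate (Al cis to H on C3) | COC(=O)/C([Al](CC(C)C)CC(C)C)=C\[C@@H](O[Al](CC(C)C)CC(C)C)/C=C(/C)[C@@H](O[Si](C)(C)C(C)(C)C)CC=C | intermediate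
14 | methyl (2Z,4S,5Z,7S)-2-(Bpin-methyl)-4-hydroxy-6-methyl-7-(TBS-oxy)deca-2,5,9-trienoate | COC(=O)/C(CB1OC(C)(C)C(C)(C)O1)=C\[C@@H](O)/C=C(/C)[C@@H](O[Si](C)(C)C(C)(C)C)CC=C | intermediate
15 | (5S)-5-[(1Z,3S)-3-(TBS-oxy)-2-methylhexa-1,5-dien-1-yl]-3-(Bpin-methyl)furan-2(5H)-one | CC1(C)OB(CC2=C[C@H](/C=C(/C)[C@@H](O[Si](C)(C)C(C)(C)C)CC=C)OC2=O)OC1(C)C | intermediate
16 | 3-methylbut-3-en-1-ol | CC(=C)CCO | starting material
17 | 3-methylbut-3-enal | CC(=C)CC=O | intermediate
18 | O-Bpin ether of 19 (pinacol borate on the C8 oxygen) | C=C1C(=O)O[C@@H](/C=C(/C)[C@@H](O[Si](C)(C)C(C)(C)C)CC=C)[C@@H]1[C@H](OB2OC(C)(C)C(C)(C)O2)CC(C)=C | intermediate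
19 | (4S,5S)-5-[(1Z,3S)-3-(TBS-oxy)-2-methylhexa-1,5-dien-1-yl]-4-[(1R)-1-hydroxy-3-methylbut-3-en-1-yl]-3-methylideneoxolan-2-one | C=C1C(=O)O[C@@H](/C=C(/C)[C@@H](O[Si](C)(C)C(C)(C)C)CC=C)[C@@H]1[C@H](O)CC(C)=C | intermediate
20 | (1R)-1-[(2S,3S)-2-[(1Z,3S)-3-(TBS-oxy)-2-methylhexa-1,5-dien-1-yl]-4-methylidene-5-oxooxolan-3-yl]-3-methylbut-3-en-1-yl 2-methylpropanoate | C=C1C(=O)O[C@@H](/C=C(/C)[C@@H](O[Si](C)(C)C(C)(C)C)CC=C)[C@@H]1[C@H](OC(=O)C(C)C)CC(C)=C | intermediate
21 | (3aS,4R,6Z,9S,10Z,11aS)-6,10-dimethyl-3-methylidene-2-oxo-9-(TBS-oxy)-2,3,3a,4,5,8,9,11a-octahydrocyclodeca[b]furan-4-yl 2-methylpropanoate | C=C1C(=O)O[C@H]2/C=C(/C)[C@@H](O[Si](C)(C)C(C)(C)C)C/C=C(/C)C[C@@H](OC(=O)C(C)C)[C@H]12 | intermediate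
22 | (3aS,4R,6Z,9S,10Z,11aS)-9-hydroxy-6,10-dimethyl-3-methylidene-2-oxo-2,3,3a,4,5,8,9,11a-octahydrocyclodeca[b]furan-4-yl 2-methylpropanoate | C=C1C(=O)O[C@H]2/C=C(/C)[C@@H](O)C/C=C(/C)C[C@@H](OC(=O)C(C)C)[C@H]12 | intermediate
23 | (1R,3S,4Z,6S,7S,8R,10S)-1,10-epoxy-3-hydroxy-8-(2-methylpropanoyloxy)germacra-4,11(13)-dien-12,6-olide (CNP0261225.1) | C=C1C(=O)O[C@H]2/C=C(/C)[C@@H](O)C[C@H]3O[C@@]3(C)C[C@@H](OC(=O)C(C)C)[C@H]12 | target

**Totals**
Total step count: 14. Longest linear sequence: 13 steps (steps 1–8 and 10–14, from 1 to 23); step 9 is a one-step side branch.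

**Three steps most likely to fail**

Step 10 (the proposed new allylboration; risks are low reactivity of the electron-poor boronate and isomerisation of 17). The fallback uses known chemistry, sets out from 12 and comes back at 19. Hydroalumination of 12 (iBu2AlH, HMPA, THF) and trapping of the α-alumino enoate with paraformaldehyde, with lactonisation on work-up, gives the 3-(hydroxymethyl)butenolide F1. CBr4/PPh3 converts it into the 3-(bromomethyl)butenolide F2. Nozaki–Hiyama-type allylation of aldehyde 17 with F2, mediated by CrCl2 (divalent chromium) in THF at 0 °C, is the known anti-selective reaction of 3-(bromomethyl)butenolides and proceeds through the same chair geometry to give 19.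

Step 12 (ring-closing metathesis to a ten-membered ring with a trisubstituted olefin; risks are oligomerisation and competing metathesis or chelation at the α-methylene lactone). The fallback sets out from 20 and comes back at 21. Thia-Michael addition of PhSH (Et3N cat., CH2Cl2) masks the exo-methylene lactone as the phenylthiomethyl lactone F3, so that the ring is closed on a substrate without the competing electron-poor olefin. Ring-closing metathesis of F3 with the same ruthenium catalyst gives the macrocyclic sulfide F4. NaIO4 (MeOH/H2O) gives the sulfoxide F5, and thermal syn-elimination (toluene, 80 °C) restores the α-methylene lactone, i.e. 21.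

Step 14 (Shi epoxidation; risk is that the innate facial bias of the macrocycle overrides the ketone and gives the 1,10-epimeric epoxide). The fallback delivers oxygen to the face opposite to the one that electrophiles attack; it sets out from 21 and comes back at 23. NBS in THF/H2O at 0 °C forms the bromonium ion on the innately preferred face, and water opens it at the tertiary C10 to give the bromohydrin F6. Ag2O (CH2Cl2) closes the ring by intramolecular SN2 displacement with inversion at C1 to give the epoxide silyl ether F7. Bu4NF/AcOH in THF removes the TBS group and gives 23.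

**Further compounds**
F1 | step 10 | (5S)-5-[(1Z,3S)-3-(TBS-oxy)-2-methylhexa-1,5-dien-1-yl]-3-(hydroxymethyl)furan-2(5H)-one | OCC1=C[C@H](/C=C(/C)[C@@H](O[Si](C)(C)C(C)(C)C)CC=C)OC1=O
F2 | step 10 | (5S)-5-[(1Z,3S)-3-(TBS-oxy)-2-methylhexa-1,5-dien-1-yl]-3-(bromomethyl)furan-2(5H)-one | BrCC1=C[C@H](/C=C(/C)[C@@H](O[Si](C)(C)C(C)(C)C)CC=C)OC1=O
F3 | step 12 | 13-(phenylsulfanyl)-11,13-dihydro derivative of 20 (C11 epimers) | c2ccccc2SCC1C(=O)O[C@@H](/C=C(/C)[C@@H](O[Si](C)(C)C(C)(C)C)CC=C)[C@@H]1[C@H](OC(=O)C(C)C)CC(C)=C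
F4 | step 12 | 13-(phenylsulfanyl)-11,13-dihydro derivative of 21 (C11 epimers) | c2ccccc2SCC1C(=O)O[C@H]3/C=C(/C)[C@@H](O[Si](C)(C)C(C)(C)C)C/C=C(/C)C[C@@H](OC(=O)C(C)C)[C@H]13
F5 | step 12 | S-oxide (sulfoxide) of F4 | O=S(CC1C(=O)O[C@H]3/C=C(/C)[C@@H](O[Si](C)(C)C(C)(C)C)C/C=C(/C)C[C@@H](OC(=O)C(C)C)[C@H]13)c2ccccc2
F6 | step 14 | 1-bromo-10-hydroxy-1,10-dihydro derivative of 21 (Br on C1 anti to OH on C10; C10 configured as in 23) | C=C1C(=O)O[C@H]2/C=C(/C)[C@@H](O[Si](C)(C)C(C)(C)C)C[C@H](Br)[C@](O)(C)C[C@@H](OC(=O)C(C)C)[C@H]12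
F7 | step 14 | 3-O-TBS ether of 23 | C=C1C(=O)O[C@H]2/C=C(/C)[C@@H](O[Si](C)(C)C(C)(C)C)C[C@H]3O[C@@]3(C)C[C@@H](OC(=O)C(C)C)[C@H]12
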